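**Retrosynthetic overview**
1. The target comes, after deprotection, from a protected 3-hydroxyisoflavanone. That comes from an isoflavone by 1,4-hydride addition and reagent-controlled hydroxylation of the resulting enolate (the order isoflavone reductase, then 3-hydroxylase). This sets the only stereocentre.
2. C3–aryl bond: the isoflavone comes from a flavanone by a 2,3-aryl shift (isoflavone-synthase logic). The shift is triggered at the enol silane, so the prenyl group can already be in place.
3. O1–C2 bond (ring C, the only ring made): the flavanone comes from a 2',6'-dihydroxychalcone by oxa-Michael closure (chalcone-isomerase logic). The chalcone comes from a Claisen–Schmidt union of an A-ring acetophenone and a B-ring aldehyde.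
4. The B-ring aldehyde comes from 2,4-dihydroxybenzaldehyde by C3-prenylation, 4-O-allylation and 2-O-methylation.
5. Ring order: A and B are bought. C is closed as a flavanone and then rewired to the isoflavonoid skeleton.

Assumption 1: acetophenone 6 is bought as a catalogue compound; it is also one Me2SO4/K2CO3 mono-methylation away from phloroacetophenone.
Assumption 2: the sense of induction in step 5 is taken from 2-substituted 1-tetralone and 3-benzylchroman-4-one enolates ((+)-reagent gives R, (−)-reagent gives S); both antipodes are sold, so the other one is used if ECD of 13 shows the opposite sense.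

**Step 1**
Reactants: 1 2,4-dihydroxybenzaldehyde; 2 prenyl bromide (1-bromo-3-methylbut-2-ene)
Product: 3 2,4-dihydroxy-3-prenylbenzaldehyde
Conditions: KOH (1.1 equiv), H2O, 0 °C to rt, 16 h
Reagents that add atoms: none
Why: Phenoxide C-alkylation (aromatic prenylation): in water the solvated resorcinolate reacts on carbon, and C3, ortho to both oxygens, is the most nucleophilic site; no stereocentre is formed.

**Step 2**
Reactants: 3 2,4-dihydroxy-3-prenylbenzaldehyde
Product: 5 4-allyloxy-2-methoxy-3-prenylbenzaldehyde, via 4-O-allyl ether 4 (not isolated)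
Conditions: allyl bromide (1.05 equiv), K2CO3, DMF, 0 °C to rt; then MeI (3 equiv), K2CO3, 40 °C
Reagents that add atoms: allyl bromide C=CCBr; iodomethane CI
Why: Two sequential Williamson ether syntheses: the free, more acidic 4-OH is allylated first because the 2-OH is tied up in a hydrogen bond to the aldehyde, and excess MeI with gentle heating then caps the chelated 2-OH.

**Step 3**
Reactants: 5 4-allyloxy-2-methoxy-3-prenylbenzaldehyde; 6 2',6'-dihydroxy-4'-methoxyacetophenone
Product: 8 (±)-4'-allyloxy-5-hydroxy-7,2'-dimethoxy-3'-prenylflavanone, via chalcone 7 (not isolated)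
Conditions: KOH (50 % aq, 10 equiv), EtOH, rt, 48 h, Ar; then AcOH to pH 6, reflux, 4 h
Reagents that add atoms: none
Why: Claisen–Schmidt condensation followed by 6-endo oxa-Michael ring closure (chalcone to flavanone): a 2',6'-dihydroxychalcone always has a phenol placed over the β-carbon and closes readily in the acetate buffer, and C2 forms racemic, which is harmless because step 4 erases it.

**Step 4**
Reactants: 8 (±)-4'-allyloxy-5-hydroxy-7,2'-dimethoxy-3'-prenylflavanone
Product: 11 4'-allyloxy-5-(tert-butyldimethylsilyloxy)-7,2'-dimethoxy-3'-prenylisoflavone, via bis-TBS enol silane 9 (not isolated), via trans-C3 iodane 10 (not isolated)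
Conditions: TBSOTf (2.5 equiv), Et3N, CH2Cl2, 0 °C to rt; cold aq NaHCO3 wash, crude 9; then PhI(OAc)2 (1.05 equiv), BF3·OEt2 (1.2 equiv), 2,6-di-tert-butyl-4-methylpyridine, CH2Cl2, −78 to −30 °C
Reagents that add atoms: tert-butyldimethylsilyl triflate CC(C)(C)[Si](C)(C)OS(=O)(=O)C(F)(F)F; (diacetoxyiodo)benzene CC(=O)OI(OC(C)=O)c1ccccc1 (its atoms stay only in 10)
Why: Proposed new method: soft enolisation fixes the flavanone as its enol silane (and masks 5-OH), whose C3 is far more nucleophilic than the prenyl and allyl alkenes or the alkoxyarenes, so one equivalent of BF3-activated PhI(OAc)2 at −78 °C attacks only C3, anti to the C2-aryl group, giving trans-iodane 10 in which the very electron-rich 2,4-dialkoxyaryl group can lie antiperiplanar to the PhI leaving group and migrates C2→C3 through a phenonium ion, after which the C2 oxocarbenium ion loses H-3 to give the isoflavone (both transient stereocentres vanish); the closest known reaction types are the hypervalent-iodine oxidative 2,3-aryl migration of flavanones to isoflavones (normally run hot in acid, where a prenyl group would not survive) and the I(III)/BF3 α-functionalisation of silyl enol ethers.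

**Step 5**
Reactants: 11 4'-allyloxy-5-(tert-butyldimethylsilyloxy)-7,2'-dimethoxy-3'-prenylisoflavone
Product: 13 (3S)-4'-allyloxy-3-hydroxy-5-(tert-butyldimethylsilyloxy)-7,2'-dimethoxy-3'-prenylisoflavanone, via sodium enolate 12 (not isolated)
Conditions: NaBH(s-Bu)3 (N-Selectride, 1.05 equiv), THF, −78 °C, 1 h; (−)-[(8,8-dichlorocamphoryl)sulfonyl]oxaziridine (1.4 equiv), THF, −78 °C, 2 h; AcOH, −78 °C
Reagents that add atoms: (−)-[(8,8-dichlorocamphoryl)sulfonyl]oxaziridine CC1(C)[C@H]2CC[C@@]13CS(=O)(=O)N4O[C@]34C2(Cl)Cl (oxygen atom); sodium tri-sec-butylborohydride [Na+].CCC(C)[BH-](C(C)CC)C(C)CC (hydride; sodium only in 12)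
Why: Conjugate hydride reduction with enolate trapping, joined to a Davis asymmetric enolate hydroxylation: the bulky hydride adds 1,4 to the hindered chromone to give the single tetrasubstituted sodium enolate, and the camphor-derived oxaziridine, which ignores isolated alkenes, delivers oxygen under reagent control to the Si face of C3, setting the quaternary (3S) carbinol, which cannot epimerise afterwards.

**Step 6**
Reactants: 13 (3S)-4'-allyloxy-3-hydroxy-5-(tert-butyldimethylsilyloxy)-7,2'-dimethoxy-3'-prenylisoflavanone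
Product: 15 (3S)-3,5,4'-trihydroxy-7,2'-dimethoxy-3'-prenylisoflavanone (target), via 5-OH allyl ether 14 (not isolated)
Conditions: K2CO3 (1.5 equiv), degassed MeOH, rt, 30 min; then morpholine (10 equiv), Pd(PPh3)4 (5 mol %), rt, Ar; pH 6 buffer work-up
Reagents that add atoms: none
Why: Base methanolysis of the carbonyl-activated aryl silyl ether followed by Tsuji–Trost deallylation (π-allyl-Pd captured by morpholine) avoids all acid, so the tertiary benzylic carbinol (which would dehydrate to the isoflavone), the o-prenylphenol and the C3 stereocentre are untouched.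

**Compound list**
1 | 2,4-dihydroxybenzaldehyde | O=Cc1ccc(O)cc1O | starting material
2 | prenyl bromide | CC(C)=CCBr | starting material
3 | 2,4-dihydroxy-3-prenylbenzaldehyde | O=Cc1ccc(O)c(CC=C(C)C)c1O | intermediate
4 | 4-allyloxy-2-hydroxy-3-prenylbenzaldehyde | O=Cc1ccc(OCC=C)c(CC=C(C)C)c1O | intermediate
5 | 4-allyloxy-2-methoxy-3-prenylbenzaldehyde | O=Cc1ccc(OCC=C)c(CC=C(C)C)c1OC | intermediate
6 | 2',6'-dihydroxy-4'-methoxyacetophenone | CC(=O)c1c(O)cc(OC)cc1O | starting material
7 | (E)-4-allyloxy-2',6'-dihydroxy-2,4'-dimethoxy-3-prenylchalcone | COc1cc(O)c(C(=O)/C=C/c2ccc(OCC=C)c(CC=C(C)C)c2OC)c(O)c1 | intermediate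
8 | (±)-4'-allyloxy-5-hydroxy-7,2'-dimethoxy-3'-prenylflavanone (racemic at C2) | COc1cc(O)c2c(c1)OC(CC2=O)c1ccc(OCC=C)c(CC=C(C)C)c1OC | intermediate
9 | (±)-2-(4-allyloxy-2-methoxy-3-prenylphenyl)-4,5-bis(TBS-oxy)-7-methoxy-2H-chromene (racemic) | COc1cc(O[Si](C)(C)C(C)(C)C)c2c(c1)OC(C=C2O[Si](C)(C)C(C)(C)C)c1ccc(OCC=C)c(CC=C(C)C)c1OC | intermediate
10 | rac-trans-3-[acetoxy(phenyl)-λ3-iodanyl]-5-O-TBS derivative of flavanone 8 (one enantiomer of the racemate drawn) | COc1cc(O[Si](C)(C)C(C)(C)C)c2c(c1)O[C@@H]([C@H](C2=O)I(OC(C)=O)c1ccccc1)c1ccc(OCC=C)c(CC=C(C)C)c1OC | intermediate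
11 | 4'-allyloxy-5-(TBS-oxy)-7,2'-dimethoxy-3'-prenylisoflavone | COc1cc(O[Si](C)(C)C(C)(C)C)c2c(c1)OC=C(C2=O)c1ccc(OCC=C)c(CC=C(C)C)c1OC | intermediate
12 | sodium C3=C4 enolate of the corresponding isoflavanone | [Na+].COc1cc(O[Si](C)(C)C(C)(C)C)c2c(c1)OCC(=C2[O-])c1ccc(OCC=C)c(CC=C(C)C)c1OC | intermediate
13 | (3S)-4'-allyloxy-3-hydroxy-5-(TBS-oxy)-7,2'-dimethoxy-3'-prenylisoflavanone | COc1cc(O[Si](C)(C)C(C)(C)C)c2c(c1)OC[C@@](O)(c1ccc(OCC=C)c(CC=C(C)C)c1OC)C2=O | intermediate
14 | (3S)-4'-allyloxy-3,5-dihydroxy-7,2'-dimethoxy-3'-prenylisoflavanone | COc1cc(O)c2c(c1)OC[C@@](O)(c1ccc(OCC=C)c(CC=C(C)C)c1OC)C2=O | intermediate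
15 | (3S)-3,5,4'-trihydroxy-7,2'-dimethoxy-3'-prenylisoflavanone | COc1cc(O)c2c(c1)OC[C@@](O)(c1ccc(O)c(CC=C(C)C)c1OC)C2=O | target

**Total step count:** 6. **Longest linear sequence:** 6 (1 → 3 → 5 → 8 → 11 → 13 → 15).

**The three steps most likely to fail**

**Step 4.** There are three risks. Silylation may open the electron-rich flavanone to the chalcone. Hydride loss or elimination from 9 or 10 may give the flavone instead of the isoflavone. The I(III) reagent may still attack the prenyl group or the alkoxyarenes.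

The fallback moves the skeletal rearrangement to the open-chain stage and uses a nucleophilic oxidant that cannot touch an isolated alkene. It sets out from 8. TBSCl/DBU in CH2Cl2 opens the flavanone by E1cB and caps both phenoxides to give the bis-TBS chalcone F1. LiOOt-Bu (TBHP, n-BuLi, THF, −20 °C) gives the racemic trans-epoxychalcone F2 by Weitz–Scheffer epoxidation. BF3·OEt2 (CH2Cl2, −78 °C) opens the oxirane at the benzylic carbon, and the aroyl group shifts 1,2 to give the α-formyldeoxybenzoin F3. TBAF/AcOH frees the phenols; one of them closes onto the formyl group, and the 2-hydroxyisoflavanone loses water to give the 5-hydroxyisoflavone F4. TBSOTf/2,6-lutidine then comes back to the route at 11.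

**Step 5.** There are again three risks. Excess hydride or warming opens the enolate by E1cB and over-reduces it to an α-methyldeoxybenzoin. Above −78 °C the 5-O-silyl group can shift to the peri enolate oxygen. The ee for an α-aryl tetrasubstituted enolate may be only moderate.

The fallback sets the stereocentre on the enone instead of the enolate. It sets out from 11. Cumene hydroperoxide, dilute aq KOH/toluene at 0 °C and 10 mol % N-(4-trifluoromethylbenzyl)cinchonidinium or -cinchoninium bromide effect an asymmetric phase-transfer Weitz–Scheffer epoxidation to the (1aR,7aS)-isoflavone epoxide F5. Of these two pseudo-enantiomers, the one that gives (1aR,7aS)-F5 is used. This oxidant also spares the prenyl group. LiBHEt3 (THF, −78 to 0 °C) reduces the ketone and opens the oxirane by SN2 attack at the acetal carbon C2, as with 1,2-anhydrosugars, leaving the C3–O bond intact. This gives the (3S)-isoflavan-3,4-diol F6 as a C4 epimer mixture. IBX (or SO3·pyridine/DMSO) oxidises only the secondary benzylic alcohol, and the sequence comes back to the route at 13.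

**Step 1.** O-alkylation, the 5-prenyl isomer and bis-prenylation keep this yield low (about 30 %).

The fallback builds the side chain by sigmatropy and metathesis. It sets out from 1. Allyl bromide/K2CO3/acetone gives 4-allyloxy-2-hydroxybenzaldehyde F7. An aromatic Claisen rearrangement (N,N-diethylaniline, 190 °C), steered to C3 by the chelated 2-OH, gives 3-allyl-2,4-dihydroxybenzaldehyde F8. Cross-metathesis with 2-methyl-2-butene (Grubbs II, CH2Cl2, 40 °C) comes back to the route at 3.

**Further compounds**
F1 | step 4 | (E)-4-allyloxy-2',6'-bis(TBS-oxy)-2,4'-dimethoxy-3-prenylchalcone | COc1cc(O[Si](C)(C)C(C)(C)C)c(C(=O)/C=C/c2ccc(OCC=C)c(CC=C(C)C)c2OC)c(O[Si](C)(C)C(C)(C)C)c1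
F2 | step 4 | rac-trans-α,β-epoxide of F1 (one enantiomer of the racemate drawn) | COc1cc(O[Si](C)(C)C(C)(C)C)c(C(=O)[C@H]2O[C@@H]2c3ccc(OCC=C)c(CC=C(C)C)c3OC)c(O[Si](C)(C)C(C)(C)C)c1
F3 | step 4 | 2-(4-allyloxy-2-methoxy-3-prenylphenyl)-3-[2,6-bis(TBS-oxy)-4-methoxyphenyl]-3-oxopropanal (α-formyldeoxybenzoin, configurationally labile) | COc1cc(O[Si](C)(C)C(C)(C)C)c(C(=O)C(C=O)c2ccc(OCC=C)c(CC=C(C)C)c2OC)c(O[Si](C)(C)C(C)(C)C)c1
F4 | step 4 | 4'-allyloxy-5-hydroxy-7,2'-dimethoxy-3'-prenylisoflavone | COc1cc(O)c2c(c1)OC=C(C2=O)c1ccc(OCC=C)c(CC=C(C)C)c1OC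
F5 | step 5 | (1aR,7aS)-2,3-epoxide of isoflavone 11 | COc1cc(O[Si](C)(C)C(C)(C)C)c2c(c1)O[C@@H]3O[C@]3(c1ccc(OCC=C)c(CC=C(C)C)c1OC)C2=O
F6 | step 5 | (3S)-4'-allyloxy-5-(TBS-oxy)-7,2'-dimethoxy-3'-prenylisoflavan-3,4-diol (C4 epimers) | COc1cc(O[Si](C)(C)C(C)(C)C)c2c(c1)OC[C@@](O)(c1ccc(OCC=C)c(CC=C(C)C)c1OC)C2O
F7 | step 1 | 4-allyloxy-2-hydroxybenzaldehyde | O=Cc1ccc(OCC=C)cc1O
F8 | step 1 | 3-allyl-2,4-dihydroxybenzaldehyde | O=Cc1ccc(O)c(CC=C)c1O
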